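**Retrosynthetic overview**
1. Target 29 ← methyl ester 28 ← bis-ketal diene 27: the C5 methyl comes from Negishi coupling of dienyl triflate 26 (made from a ring-A enone, C5=O), the acetonyl group from an allyl group (Wacker), and the C10 ketone from a nitro group (Nef).
2. Key disconnection (ring B, bonds C11–C12 and C10–C9): amine-catalysed formal [4+2] of the monocyclic ring-A dienone 18 with (E)-1-nitropropene 20; the nitro group carries the later carbonyl carbon C10 as a nucleophile, so C10 bonds to the acceptor carbon C9 with reversed polarity.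
3. Enabling feature: C7, the ring-fusion end of the target's ring-A diene (C4=C5–C6=C7), is the β-carbon of a latent enone (C5=O, C6=C7); this makes the ring CH2 C12 a γ-donor and the propenyl terminus C9 a δ-acceptor, and because C9 and C11 (α to C10) and C12 (γ to the enone) can epimerise, ring B settles into the all-equatorial target arrangement from C13 alone.
4. Ring A (C4, C5, C6, C7, C12, C13): organocatalytic Robinson-type annulation of dienone 8 with β-keto ester 13 (sets C13), then decarboxylation and C4 allylation.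
5. Side chain C14–C19 with quaternary C16: Sharpless epoxidation of enynol 1, siloxymethyl-migrating epoxide rearrangement, Wittig, carboalumination–iodination, Heck; ring A is formed first (step 8), ring B second (step 12).

Key step: step 12

Remark (assumption): target carbons are numbered along the chain C1H3–C2(=O)–C3H2–C4=C5(CH3)–C6H=C7–C8H2–C9H(CH3)–C10(=O)–C11H(CH3)–C12H–C13H–C14H=C15(CH3)–C16(CH3)(CH2OH)–C17H=C18H–C19O2H (ring A = C4, C5, C6, C7, C12, C13; ring B = C7 to C12; target = 9S,11R,12R,13S,16S); R* stands for the protected side chain (1E,3S,4E)-3-(tert-butyldimethylsilyloxymethyl)-6-methoxy-2,3-dimethyl-6-oxohexa-1,4-dien-1-yl (C14–C19); the facial sense of the cinchona amine in step 8 is assumed by analogy, and the quinidine-derived pseudoenantiomer would be used if it proves opposite.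

**Step 1**
Reactants: 1 (E)-3-methylpent-2-en-4-yn-1-ol
Product: 2 [(2S,3S)-3-ethynyl-3-methyloxiran-2-yl]methanol
Conditions: Ti(OiPr)4 (10 mol%), L-(+)-diethyl tartrate (12 mol%), t-BuOOH, 4 Å MS, CH2Cl2, −20 °C
Reagents that add atoms: tert-butyl hydroperoxide CC(C)(C)OO
Why: Sharpless asymmetric epoxidation of a 3,3-disubstituted (E)-allylic alcohol, in which the L-(+)-tartrate should deliver oxygen to the face that gives the (2S,3S)-epoxide, the source of the later C16 configuration.

**Step 2**
Reactants: 2 [(2S,3S)-3-ethynyl-3-methyloxiran-2-yl]methanol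
Product: 3 tert-butyl{[(2S,3S)-3-ethynyl-3-methyloxiran-2-yl]methoxy}dimethylsilane
Conditions: TBSCl, imidazole, DMF, 0 °C → rt
Reagents that add atoms: tert-butyldimethylsilyl chloride CC(C)(C)[Si](C)(C)Cl
Why: Standard silylation of the primary alcohol, which also installs the migrating siloxymethyl group for step 3 without touching the stereocentres.

**Step 3**
Reactants: 3 tert-butyl{[(2S,3S)-3-ethynyl-3-methyloxiran-2-yl]methoxy}dimethylsilane
Product: 4 (S)-2-{[(tert-butyldimethylsilyl)oxy]methyl}-2-methylbut-3-ynal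
Conditions: MeAl(OAr)2 (Ar = 4-bromo-2,6-di-tert-butylphenyl; 20 mol%), CH2Cl2, −78 → −40 °C
Reagents that add atoms: none
Why: Lewis-acid-promoted rearrangement of an epoxy silyl ether to a β-siloxy aldehyde (semipinacol type): the epoxide opens at the tertiary propargylic carbon and the siloxymethyl group migrates anti from C2 to C3, so C3 is inverted and becomes the quaternary C16 with the configuration of the target.

**Step 4**
Reactants: 4 (S)-2-{[(tert-butyldimethylsilyl)oxy]methyl}-2-methylbut-3-ynal
Product: 5 methyl (S,E)-4-{[(tert-butyldimethylsilyl)oxy]methyl}-4-methylhex-2-en-5-ynoate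
Conditions: Ph3P=CHCO2Me, toluene, 80 °C
Reagents that add atoms: methyl (triphenylphosphoranylidene)acetate COC(=O)C=P(c1ccccc1)(c1ccccc1)c1ccccc1
Why: Wittig olefination with a stabilised ylide should give the (E)-enoate (C17=C18), and the α-quaternary aldehyde cannot epimerise.

**Step 5**
Reactants: 5 methyl (S,E)-4-{[(tert-butyldimethylsilyl)oxy]methyl}-4-methylhex-2-en-5-ynoate
Product: 6 methyl (S,2E,5E)-4-{[(tert-butyldimethylsilyl)oxy]methyl}-6-iodo-4,5-dimethylhexa-2,5-dienoate
Conditions: Me3Al, Cp2ZrCl2 (25 mol%), H2O (1 equiv), CH2Cl2, −30 °C; then I2, THF, −30 → 0 °C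
Reagents that add atoms: trimethylaluminium C[Al](C)C; iodine II
Why: Zirconium-catalysed syn-carboalumination (Negishi) places the methyl on the internal alkyne carbon and aluminium on the terminus, and iodinolysis with retention should give the (E)-iodide that fixes the C14=C15 geometry.

**Step 6**
Reactants: 6 methyl (S,2E,5E)-4-{[(tert-butyldimethylsilyl)oxy]methyl}-6-iodo-4,5-dimethylhexa-2,5-dienoate, 7 but-3-en-2-one
Product: 8 methyl (S,2E,5E,7E)-4-{[(tert-butyldimethylsilyl)oxy]methyl}-4,5-dimethyl-9-oxodeca-2,5,7-trienoate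
Conditions: Pd(OAc)2 (5 mol%), Bu4NCl, NaHCO3, DMF, 40 °C
Reagents that add atoms: none
Why: Heck coupling of the alkenyl iodide with the vinyl ketone proceeds with retention of the iodide geometry and should give the (E,E)-dienone (C13=C4 bond of the future ring A).

**Step 7**
Reactants: 9 2,2-dimethyl-1,3-dioxane-4,6-dione (Meldrum's acid), 10 (E)-but-2-enoyl chloride, 11 prop-2-en-1-ol
Product: 13 allyl (E)-3-oxohex-4-enoate, via acyl Meldrum's acid 12 (not isolated)
Conditions: pyridine, CH2Cl2, 0 °C; then allyl alcohol, toluene, 90 °C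
Reagents that add atoms: none
Why: C-acylation of Meldrum's acid followed by alcoholysis with loss of acetone and CO2 is the standard route to β-keto esters.

**Step 8**
Reactants: 8 methyl (S,2E,5E,7E)-4-{[(tert-butyldimethylsilyl)oxy]methyl}-4,5-dimethyl-9-oxodeca-2,5,7-trienoate, 13 allyl (E)-3-oxohex-4-enoate
Product: 16 allyl trans-4-oxo-2-[(E)-prop-1-enyl]-6-R*-cyclohex-2-ene-1-carboxylate (C13 as in the target), via Michael adduct 14 (not isolated), via aldol 15 (not isolated)
Conditions: 9-amino-9-deoxy-epi-quinine (20 mol%), PhCO2H (40 mol%), toluene, rt → 60 °C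
Reagents that add atoms: none
Why: Amine-catalysed Robinson-type annulation (iminium-activated Michael addition of the β-keto ester carbon C12 to C13, enamine aldol of the C6 methyl onto the C7 ketone, dehydration), in which the chiral primary amine selects the face at C13 and the C12 ester centre equilibrates to trans.

**Step 9**
Reactants: 16 allyl trans-4-oxo-2-[(E)-prop-1-enyl]-6-R*-cyclohex-2-ene-1-carboxylate
Product: 17 (S)-5-R*-3-[(E)-prop-1-enyl]cyclohex-2-en-1-one
Conditions: Pd(OAc)2 (5 mol%), PPh3 (20 mol%), HCO2H, Et3N, THF, 40 °C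
Reagents that add atoms: none
Why: Tsuji deallylation–decarboxylation: zerovalent palladium formed in situ ionises the allyl ester, formate reduces the allyl fragment to propene, and the vinylogous β-keto acid loses CO2, leaving C13 untouched.

**Step 10**
Reactants: 17 (S)-5-R*-3-[(E)-prop-1-enyl]cyclohex-2-en-1-one
Product: 18 trans-6-allyl-5-R*-3-[(E)-prop-1-enyl]cyclohex-2-en-1-one (allyl on C4, trans to R* on C13)
Conditions: LiN(iPr)2, THF, −78 °C; then allyl bromide, −78 → −20 °C
Reagents that add atoms: allyl bromide C=CCBr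
Why: Kinetic α′-enolate alkylation at C4, with the allyl group expected to enter trans to the C13 substituent (this centre later becomes sp2, so its configuration is not critical).

**Step 11**
Reactants: 19 1-nitropropan-2-ol
Product: 20 (E)-1-nitroprop-1-ene
Conditions: phthalic anhydride, 150–180 °C, distillation at reduced pressure
Reagents that add atoms: none
Why: Dehydration of a β-nitro alcohol with phthalic anhydride, the nitroalkene being distilled from the melt as the (E)-isomer.

**Step 12**
Reactants: 18 trans-6-allyl-5-R*-3-[(E)-prop-1-enyl]cyclohex-2-en-1-one, 20 (E)-1-nitroprop-1-ene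
Product: 22 bicyclic nitro enone (ring A: C5=O, C6=C7, C4-allyl, C13-R*; ring B: C8H2, C9H(CH3), C10H(NO2), C11H(CH3), C12H; H12/H13 trans; diastereomer mixture at C9–C11), via vinylogous Michael adduct 21 (not isolated)
Conditions: 9-amino-9-deoxy-epi-quinine (20 mol%), 2-fluorobenzoic acid (40 mol%), toluene, 40 °C
Reagents that add atoms: none
Why: Proposed new method: the primary amine condenses with the C5 ketone of 18 and the iminium is deprotonated at the ring γ-carbon C12 to a cross-conjugated trienamine (N–C5=C6–C7(=C12)–C8=C9), whose C12 adds to C11 of 20, after which the tethered nitronate carbon C10 adds to C9 of the regenerated dienyl iminium (1,6-addition) and hydrolysis returns the enone with C8 as CH2, a formal [4+2] that makes C11–C12 and C10–C9 in one flask. The closest known reaction types are the dienamine-catalysed vinylogous (γ) Michael addition of 3-substituted cyclohex-2-enones to nitroalkenes and the trienamine [4+2] of 2,4-dienals with nitroalkenes; new here is the cross-conjugated trienamine of a cyclic 3-alkenyl enone, so that the second bond closes onto the δ-carbon. Ring B closes by a 6-endo-trig conjugate addition of the nitronate carbon C10 onto C9. C12 is set anti to the C13 substituent of the half-chair trienamine and stays correctable (γ to the enone), C9–C11 form under kinetic control and are corrected in step 13, and the nitro group carries C10 as a carbanion (polarity reversal of the later carbonyl). The step needs attack through C12 and not through C6, C4 or the C9 methyl: C7 is fully substituted so no 1,4-closure competes, C4 is a hindered methine, and only the C12 adduct can close a six-membered ring onto an unhindered secondary carbon, whereas an adduct through the C9 methyl could close only onto C7 with formation of a quaternary spiro centre.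

**Step 13**
Reactants: 22 bicyclic nitro enone
Product: 23 bicyclic enedione (C10=O; 9S,11R,12R as in the target; C4-allyl, C13-R*)
Conditions: NaOMe, MeOH, 0 °C; then TiCl3 (aq.), NH4OAc buffer, rt; then DBU (cat.), CH2Cl2, rt
Reagents that add atoms: water O
Why: Reductive Nef reaction (nitronate reduced by trivalent titanium to the imine, then hydrolysed), after which DBU equilibrates C9 and C11 (α to C10) and, if needed, C12 (γ to the enone) to the all-equatorial arrangement of the target.

**Step 14**
Reactants: 23 bicyclic enedione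
Product: 24 trione (C4–CH2–C(=O)–CH3 in place of C4-allyl)
Conditions: PdCl2 (10 mol%), CuCl, O2 (1 atm), DMF–H2O, rt
Reagents that add atoms: water O
Why: Wacker oxidation converts the terminal alkene into the methyl ketone (Markovnikov), while the trisubstituted and conjugated alkenes are not attacked by divalent palladium under these conditions.

**Step 15**
Reactants: 24 trione
Product: 25 bis(ethylene ketal) enone (dioxolanes at C2 and C10; enone C5=O, C6=C7 free)
Conditions: Me3SiOCH2CH2OSiMe3, Me3SiOTf (5 mol%), CH2Cl2, −78 → −20 °C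
Reagents that add atoms: 1,2-bis(trimethylsilyloxy)ethane C[Si](C)(C)OCCO[Si](C)(C)C
Why: Silyl-triflate-catalysed ketalisation with the bis-silyl glycol should protect the two saturated ketones before the conjugated, α-branched enone reacts, as in the selective ketalisation of saturated over conjugated ketones in octalenediones.

**Step 16**
Reactants: 25 bis(ethylene ketal) enone
Product: 26 dienyl triflate (C4=C5(OTf)–C6=C7)
Conditions: LiN(iPr)2, THF, −78 °C; then PhNTf2, −78 → 0 °C
Reagents that add atoms: N-phenylbis(trifluoromethanesulfonimide) O=S(=O)(N(c1ccccc1)S(=O)(=O)C(F)(F)F)C(F)(F)F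
Why: Kinetic deprotonation at the α′-carbon C4 gives the cross-conjugated dienolate, and O-triflation fixes the homoannular C4=C5/C6=C7 diene of the target.

**Step 17**
Reactants: 26 dienyl triflate
Product: 27 bis-ketal diene (C5–CH3; C4=C5–C6=C7)
Conditions: Me2Zn, Pd(PPh3)4 (5 mol%), THF, 0 °C → rt
Reagents that add atoms: dimethylzinc C[Zn]C
Why: Negishi coupling (oxidative addition of zerovalent palladium into the dienyl triflate, transmetalation, reductive elimination) installs the C5 methyl with the diene position retained and tolerates the methyl ester.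

**Step 18**
Reactants: 27 bis-ketal diene
Product: 28 methyl ester of the target (free C2 and C10 ketones, free C16–CH2OH)
Conditions: HCl (1 M aq.), THF, 0 °C → rt
Reagents that add atoms: water O
Why: Mild aqueous acid hydrolyses both dioxolanes and the primary silyl ether in one operation, C9 and C11 staying in their thermodynamic configuration.

**Step 19**
Reactants: 28 methyl ester of the target
Product: 29 target acid CNP0260948.1 (9S,11R,12R,13S,16S)
Conditions: Me3SnOH, ClCH2CH2Cl, 70 °C; then HCl (0.1 M aq.) work-up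
Reagents that add atoms: trimethyltin hydroxide C[Sn](C)(C)O
Why: Trimethyltin hydroxide cleaves the methyl ester under near-neutral conditions, which avoids base-induced conjugation of the acetonyl ketone with the diene.

**Compound list**
1 | (E)-3-methylpent-2-en-4-yn-1-ol | OC/C=C(\C)C#C | starting material
2 | [(2S,3S)-3-ethynyl-3-methyloxiran-2-yl]methanol | OC[C@@H]1O[C@@]1(C)C#C | intermediate
3 | tert-butyl{[(2S,3S)-3-ethynyl-3-methyloxiran-2-yl]methoxy}dimethylsilane | CC(C)(C)[Si](C)(C)OC[C@@H]1O[C@@]1(C)C#C | intermediate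
4 | (S)-2-{[(tert-butyldimethylsilyl)oxy]methyl}-2-methylbut-3-ynal | O=C[C@@](C)(C#C)CO[Si](C)(C)C(C)(C)C | intermediate
5 | methyl (S,E)-4-{[(tert-butyldimethylsilyl)oxy]methyl}-4-methylhex-2-en-5-ynoate | C#C[C@](C)(/C=C/C(=O)OC)CO[Si](C)(C)C(C)(C)C | intermediate
6 | methyl (S,2E,5E)-4-{[(tert-butyldimethylsilyl)oxy]methyl}-6-iodo-4,5-dimethylhexa-2,5-dienoate | I/C=C(\C)[C@](C)(/C=C/C(=O)OC)CO[Si](C)(C)C(C)(C)C | intermediate
7 | but-3-en-2-one | CC(=O)C=C | starting material
8 | methyl (S,2E,5E,7E)-4-{[(tert-butyldimethylsilyl)oxy]methyl}-4,5-dimethyl-9-oxodeca-2,5,7-trienoate | CC(=O)/C=C/C=C(\C)[C@](C)(/C=C/C(=O)OC)CO[Si](C)(C)C(C)(C)C | intermediate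
9 | 2,2-dimethyl-1,3-dioxane-4,6-dione | CC1(C)OC(=O)CC(=O)O1 | starting material
10 | (E)-but-2-enoyl chloride | C/C=C/C(Cl)=O | starting material
11 | prop-2-en-1-ol | C=CCO | starting material
12 | 5-[(E)-1-hydroxybut-2-enylidene]-2,2-dimethyl-1,3-dioxane-4,6-dione | CC1(C)OC(=O)C(=C(O)/C=C/C)C(=O)O1 | intermediate (not isolated)
13 | allyl (E)-3-oxohex-4-enoate | C/C=C/C(=O)CC(=O)OCC=C | intermediate
14 | allyl 2-[(E)-but-2-enoyl]-5-oxo-3-R*-hexanoate (C13 as in the target, C12 epimers) | CC(=O)C[C@@H](/C=C(\C)[C@](C)(/C=C/C(=O)OC)CO[Si](C)(C)C(C)(C)C)C(C(=O)OCC=C)C(=O)/C=C/C | intermediate (not isolated)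
15 | allyl 2-hydroxy-4-oxo-2-[(E)-prop-1-enyl]-6-R*-cyclohexane-1-carboxylate | O=C1CC(O)(/C=C/C)C(C(=O)OCC=C)[C@H](/C=C(\C)[C@](C)(/C=C/C(=O)OC)CO[Si](C)(C)C(C)(C)C)C1 | intermediate (not isolated)
16 | allyl trans-4-oxo-2-[(E)-prop-1-enyl]-6-R*-cyclohex-2-ene-1-carboxylate | O=C1C=C(/C=C/C)[C@@H](C(=O)OCC=C)[C@H](/C=C(\C)[C@](C)(/C=C/C(=O)OC)CO[Si](C)(C)C(C)(C)C)C1 | intermediate
17 | (S)-5-R*-3-[(E)-prop-1-enyl]cyclohex-2-en-1-one | O=C1C=C(/C=C/C)C[C@H](/C=C(\C)[C@](C)(/C=C/C(=O)OC)CO[Si](C)(C)C(C)(C)C)C1 | intermediate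
18 | trans-6-allyl-5-R*-3-[(E)-prop-1-enyl]cyclohex-2-en-1-one | O=C1C=C(/C=C/C)C[C@H](/C=C(\C)[C@](C)(/C=C/C(=O)OC)CO[Si](C)(C)C(C)(C)C)[C@H]1CC=C | intermediate
19 | 1-nitropropan-2-ol | CC(O)C[N+](=O)[O-] | starting material
20 | (E)-1-nitroprop-1-ene | C/C=C/[N+](=O)[O-] | intermediate
21 | 6-allyl-4-(1-nitropropan-2-yl)-5-R*-3-[(E)-prop-1-enyl]cyclohex-2-en-1-one (C12–C11 bond trans to R*) | O=C1C=C(/C=C/C)[C@@H](C(C)C[N+](=O)[O-])[C@H](/C=C(\C)[C@](C)(/C=C/C(=O)OC)CO[Si](C)(C)C(C)(C)C)[C@H]1CC=C | intermediate (not isolated)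
22 | bicyclic nitro enone (C5=O, C6=C7, C10–NO2, C4-allyl, C13-R*; C9–C11 mixture) | O=C1C=C2CC(C)C([N+](=O)[O-])C(C)[C@H]2[C@H](/C=C(\C)[C@](C)(/C=C/C(=O)OC)CO[Si](C)(C)C(C)(C)C)[C@H]1CC=C | intermediate
23 | bicyclic enedione (C5=O, C6=C7, C10=O; 9S,11R,12R; C4-allyl) | O=C1C=C2C[C@H](C)C(=O)[C@H](C)[C@H]2[C@H](/C=C(\C)[C@](C)(/C=C/C(=O)OC)CO[Si](C)(C)C(C)(C)C)[C@H]1CC=C | intermediate
24 | trione (C4-acetonyl, C5 enone, C10 ketone) | O=C1C=C2C[C@H](C)C(=O)[C@H](C)[C@H]2[C@H](/C=C(\C)[C@](C)(/C=C/C(=O)OC)CO[Si](C)(C)C(C)(C)C)[C@H]1CC(C)=O | intermediate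
25 | bis(ethylene ketal) enone (dioxolanes at C2 and C10) | O=C1C=C2C[C@H](C)C3(OCCO3)[C@H](C)[C@H]2[C@H](/C=C(\C)[C@](C)(/C=C/C(=O)OC)CO[Si](C)(C)C(C)(C)C)[C@H]1CC1(C)OCCO1 | intermediate
26 | dienyl triflate (C4=C5(OTf)–C6=C7) | CC1(OCCO1)CC1=C(OS(=O)(=O)C(F)(F)F)C=C2C[C@H](C)C3(OCCO3)[C@H](C)[C@H]2[C@@H]1/C=C(\C)[C@](C)(/C=C/C(=O)OC)CO[Si](C)(C)C(C)(C)C | intermediate
27 | bis-ketal diene (C5–CH3) | CC1(OCCO1)CC1=C(C)C=C2C[C@H](C)C3(OCCO3)[C@H](C)[C@H]2[C@@H]1/C=C(\C)[C@](C)(/C=C/C(=O)OC)CO[Si](C)(C)C(C)(C)C | intermediate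
28 | methyl ester of the target | CC(=O)CC1=C(C)C=C2C[C@H](C)C(=O)[C@H](C)[C@H]2[C@@H]1/C=C(\C)[C@](C)(/C=C/C(=O)OC)CO | intermediate
29 | CNP0260948.1 (9S,11R,12R,13S,16S) | CC(=O)CC1=C(C)C=C2C[C@H](C)C(=O)[C@H](C)[C@H]2[C@@H]1/C=C(\C)[C@](C)(/C=C/C(=O)O)CO | target

**Step count and risks**
Total steps: 19 (steps 7 and 11 prepare the two small partners). Longest linear sequence: 17 (steps 1–6, 8–10, 12–19).

Step 12 (Proposed new method). What may go wrong is loss of site control in the polyenamine (bond formation through the C9 methyl or through C4 instead of C12), or arrest after the first conjugate addition without ring closure. The fallback uses known reactions, sets out from 18 and returns at 22. Thermodynamic silylation of 18 (t-BuMe2SiOTf, Et3N, CH2Cl2) gives the linear silyl dienol ether F1, whose γ-carbon C12 adds to 20 in a SnCl4-promoted vinylogous Mukaiyama–Michael reaction to give, after mild aqueous work-up, nitro enone 21 (isolated in this variant). DBU in MeCN then closes ring B by intramolecular conjugate addition of the nitronate to C9 and gives 22.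

Step 5. What may go wrong is attack of Me3Al on the unsaturated ester, or sluggish carbometalation next to the quaternary carbon. The fallback sets out from 4 and returns at 6. NaBH4 reduction of 4 gives the alkynol F2; zirconium-catalysed carboalumination–iodination of the free alcohol (carried as its aluminium alkoxide) gives the iodo alcohol F3; Dess–Martin oxidation gives the iodo aldehyde F4; Wittig olefination with Ph3P=CHCO2Me then gives 6.

Step 18. What may go wrong is acid-promoted migration of the ring-A diene, or of the C4=C5 bond into conjugation with the C2 ketone, while the ketals are hydrolysed. The fallback sets out from 27 and returns at 28. Neutral transketalisation with PdCl2(MeCN)2 (cat.) in wet acetone gives the diketone silyl ether F5, and buffered fluoride (HF·pyridine, pyridine, THF) then removes the silyl group to give 28.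

**Further compounds**
F1 | step 12 | tert-butyl{[trans-6-allyl-5-R*-3-((E)-prop-1-enyl)cyclohexa-1,3-dien-1-yl]oxy}dimethylsilane | CC(C)(C)[Si](C)(C)OC1=CC(/C=C/C)=C[C@H](/C=C(\C)[C@](C)(/C=C/C(=O)OC)CO[Si](C)(C)C(C)(C)C)[C@H]1CC=C
F2 | step 5 | (R)-2-{[(tert-butyldimethylsilyl)oxy]methyl}-2-methylbut-3-yn-1-ol | OC[C@@](C)(C#C)CO[Si](C)(C)C(C)(C)C
F3 | step 5 | (R,E)-2-{[(tert-butyldimethylsilyl)oxy]methyl}-4-iodo-2,3-dimethylbut-3-en-1-ol | OC[C@@](C)(/C(C)=C/I)CO[Si](C)(C)C(C)(C)C
F4 | step 5 | (S,E)-2-{[(tert-butyldimethylsilyl)oxy]methyl}-4-iodo-2,3-dimethylbut-3-enal | O=C[C@@](C)(/C(C)=C/I)CO[Si](C)(C)C(C)(C)C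
F5 | step 18 | tert-butyldimethylsilyl ether of 28 (free C2 and C10 ketones) | CC(=O)CC1=C(C)C=C2C[C@H](C)C(=O)[C@H](C)[C@H]2[C@@H]1/C=C(\C)[C@](C)(/C=C/C(=O)OC)CO[Si](C)(C)C(C)(C)C
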